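(The numbers in the tables come from a simulation from invented constants; the scatter is artificial.)

The constant I needed before charging the spring run was one the earlier runs could give me.

| flask | starting material | partner | free catalyst | time |
|---|---|---|---|---|
| midnight | 0.400 M | 1.20 M | 0.0120 M |  |
| noon | 0.200 M | 1.00 M | 0.0120 M |  |
| dawn | 0.400 M | 1.20 M | 0.00600 M |  |
| summer | 0.800 M | 1.20 M | 0.0120 M |  |
| spring | 2.00 M | 6.00 M | 0.0120 M | 42 min |

| run | time / min | [starting material] / M |
|---|---|---|
| midnight run | 1.7 | 0.319 |
| midnight run | 2.9 | 0.296 |
| midnight run | 4.9 | 0.265 |
| midnight run | 8.4 | 0.228 |
| midnight run | 14 | 0.200 |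
| midnight run | 25 | 0.183 |
| midnight run | 42 | 0.177 |
| noon run | 1.7 | 0.157 |
| noon run | 2.9 | 0.147 |
| noon run | 4.9 | 0.134 |
| noon run | 8.4 | 0.127 |
| noon run | 14 | 0.116 |
| noon run | 25 | 0.098 |
| noon run | 42 | 0.097 |
| dawn run | 1.7 | 0.352 |
| dawn run | 2.9 | 0.331 |
| dawn run | 4.9 | 0.303 |
| dawn run | 8.4 | 0.283 |
| dawn run | 14 | 0.241 |
| dawn run | 25 | 0.225 |
| dawn run | 42 | 0.215 |
| summer run | 1.7 | 0.678 |
| summer run | 2.9 | 0.620 |
| summer run | 4.9 | 0.554 |
| summer run | 8.4 | 0.479 |
| summer run | 14 | 0.432 |
| summer run | 25 | 0.388 |
| summer run | 42 | 0.367 |

(scatter of a reading: 0.004 M)

- Overall: starting material + partner -> target, with free catalyst as catalyst.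
- Constant volume, constant temperature.
- Bound and free are read together.
- An order is taken over about fifteen percent of the charge, up and down.

- reaction order in [starting material] at the outset, round the charge of the midnight run, defined at two percent of the starting material turned into target (one fixed amount of target, the same in the runs compared)
- reaction order in [partner] at the outset, round the charge of the midnight run, defined at two percent of the starting material turned into target
- the noon run starts with 0.200 M less of starting material and of partner than the midnight run, and with no target. Compared where both hold the same amount of starting material, once fifteen percent of what the noon run was charged with has turned into target, is the noon run faster, slower or alike (within a tenth)?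
- starting material in the spring run at 42 min, as a share of the starting material charged

By 1.7 min, the summer run, charged with 0.800 M of starting material against 0.400 M in the midnight run at the same partner and free catalyst, had lost 1.51 times as much, less than the ratio of the charges, 2.00. I read that as saturation and got 0.820 M for H, the half-binding concentration: the starting material at which the rate stands at half its ceiling, the Michaelis constant of this flask, read at partner 1.20 M. It is a rough reading, since the scatter is 4.94% of the smaller drop.

With H held fixed, the order in starting material at a concentration S is H/(H+S), which is also the share of catalyst left free. That gave me 0.672 for the midnight charge, 0.506 for the summer charge and 0.291 for the spring charge.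

The decision was whether the spring run could keep 0.0120 M of free catalyst and 42 min. The dawn run, with half the catalyst of the midnight run, stalled higher, at 0.215 M against 0.177 M, so I took the stall to be lost catalyst. The summer run made 0.433 M of target against 0.223 M in the midnight run.

At the same partner and free catalyst, these two runs had turned 55.8% of the charge in the midnight run and 54.1% in the summer run by 42 min. I took those shares as readings from two charges, not as a rule, and carrying them to the larger charge of the spring run was an extrapolation. The spring run had 5.00 times the partner of the midnight run, so I expected it to turn a larger share. I left the catalyst unchanged, and my estimate was an order of 0.672 round the midnight charge and under 44.2% left in the spring run.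

The forecast gave 0.7 and 0.6 for the orders, faster for the noon run and 25% for the spring run: “the extrapolated kinetics and catalyst death leave about 25%”.

    free catalyst + starting material ⇌ catalyst-substrate complex (82.80 L mol⁻¹ min⁻¹, 33.42 min⁻¹)
    catalyst-substrate complex + partner → target + free catalyst (11.34 L mol⁻¹ min⁻¹)
    2 free catalyst → 2 spent catalyst (45.30 L mol⁻¹ min⁻¹)
    partner → lost reagent (0.03588 min⁻¹)

The simulation gave 0.68 and 0.87 for the orders, faster for the noon run, and 9.90% of the starting material left in the spring run, which is 1.80 M of target. H/(H+S) at the midnight charge stands at 0.672 beside that first order. With H held fixed, saturation put the noon run, charged with 0.200 M, at 0.598 of the midnight rate. The rates near the start, 0.030 M min⁻¹ and 0.062 M min⁻¹, stand at 0.484, which leaves a factor 0.809 for partner going from 1.20 M to 1.00 M.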